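The earlier runs and the new flask stem from a simulated flask for an exercise; the scatter is artificial.

The substrate charged stays in the flask in one form or another, so each target reading is a share of a fixed whole. In the amber run at 6.00 h, 17 % is substrate, 22 % is target, and 61.0 % stands in forms not read. The amber run is the asked flask, followed so far.

all flasks: catalyst 0.64 mM

| flask | substrate | partner | remark | time |
|---|---|---|---|---|
| amber | 12 mM | 48 mM | the very flask that is asked about, followed so far |  |
| green | 8 mM | 48 mM | run made earlier |  |
| flask | 12 mM | 48.0 mM |  | 10 h |

| run | time / h | target / % | substrate / % |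
|---|---|---|---|
| amber | 0.500 | 7 | 79 |
| amber | 0.667 | 16 | 75 |
| amber | 1.00 | 22 | 66 |
| amber | 1.50 | 26 | 56 |
| amber | 2.50 | 31 | 39 |
| amber | 4.00 | 26 | 31 |
| amber | 6.00 | 22 | 17 |
| green | 0.250 | 7 | 88 |
| green | 0.833 | 18 | 71 |
| green | 1.33 | 21 | 57 |
| green | 2.00 | 29 | 48 |
| green | 3.00 | 29 | 37 |
| green | 4.00 | 28 | 28 |
| green | 5.00 | 26 | 22 |

(each reading ± 2 percentage points)

- Thursday's: at 10 h take out 90 % of the target then present, then wait 3.0 h
- Tuesday's: change nothing and wait 3.0 h more
- Friday's: at 10 h add partner, 100 % of the amount charged, then wait 3.0 h
- Sunday's: at 10 h add catalyst, 100 % of the amount charged, then wait 3.0 h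

- target taken out counts as made
- additions bring no volume worth counting

- target, in percent of the substrate first charged, at 10 h
- what to do for the largest gain in target; "none" if nothing gains more than 2 percentage points (Thursday's / Tuesday's / Friday's / Sunday's / none)
- target present, with what was taken out counted in, in percent of the substrate first charged, after Thursday's
- target present, with what was taken out counted in, in percent of the substrate first charged, after Friday's

1. At 1.00 h the amber run has used 34.0 % of its substrate and holds 22 % target, so the selectivity reads about 0.647.

2. The highest amber reading of c(target) is 31 % at 2.50 h, good to 2 percentage points, so this reckoning takes making and loss as roughly balanced near that time. Substrate falls by 0.100 h⁻¹ of the charge. Dividing the making rate by c(target) gives the loss constant of target 0.209 h⁻¹, a pseudo-first-order constant and a life of 3.32 h.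

3. Late on, c(target) should relax at this constant towards a holding level, where inflow equals loss. The amber tail gives 14.3 % and the green tail 20.2 %, with a mean of 17.2 %. This is the weak link.

4. From the last amber reading, this reckoning puts target at 10 h at 19.3 %.

5. Thursday's leaves 1.93 % in the flask, which climbs back to 9.06 %. The total is 26.4 %, a gain of 7.1 points, larger than the margin. This reckoning therefore chooses Thursday's.

The forecast differs: 17 %, none, 18.5 % and 14 %, on the ground that “about 2% more substrate converts”.

The flask gives 18.9 %. The best choice is Thursday's, reaching 27.7 %, a gain of 8.7 points; Friday's gives 19.5 %, and Tuesday's changes target by −1.9 points.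

    substrate + partner ⇌ target (K = 42.0 M⁻¹, k = 0.111 M⁻¹ min⁻¹)
    substrate + partner ⇌ isomer of the product A (K = 138 M⁻¹, k = 0.0444 M⁻¹ min⁻¹)
    target + catalyst ⇌ isomer of the product A + catalyst, rate k3*[catalyst]*[target] forward; the back reaction follows from the equilibrium constant (k = 4.54 M⁻¹ min⁻¹)
    target + catalyst ⇌ isomer of the product B + catalyst, rate k4*[catalyst]*[target] forward; the back reaction follows from the equilibrium constant (K = 1.84, k = 2.16 M⁻¹ min⁻¹)

Every step in this scheme runs both ways. After Thursday's removal, 1.89 % target stays in the flask, and it rises by 8.7 points in 3.0 h. The level can now be reforged: Tuesday's change and the loss constant 0.209 h⁻¹ put it at 14.8 %, lower than the tails gave. The neighbouring flask differs in time alone and is left until 40 h. The same relaxation from 18.9 % gives it 14.8 % target, and that flask holds 14.9 %.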